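Remark on the chemistry: positions carry the numbers of the target (ring A C1–C5, cyclobutane C1/C5/C6/C10, ring C C6–C10, lactone O6–C12(=O)–C11(C13)=C7, C14 the methyl on C10, C15 the methyl on C4). β is the face of ring A from which the C1–C10 and C5–C6 bonds leave, α the face of H1 and H5. The SMILES strings supplied for the precursor, the product and the three alternative products were checked centre by centre against the target and needed no correction.

## Structural features

The target is a tetracyclic sesquiterpenoid lactone. Cyclopentane ring A (C1–C5) and cyclopentane ring C (C6–C10) are fused to opposite bonds of a cyclobutane (C1/C5/C6/C10), and a butenolide (O6–C12–C11=C7) is fused to ring C at C6–C7. Both five-membered rings stand on the same face of the four-membered ring (cis-syn-cis). H1, H5, the C10 methyl and the lactone oxygen on C6 share the other face, so the molecule is a bowl. There are seven stereocentres: C1, C5, C6 and C10 are contiguous on the cyclobutane (C6 and C10 fully substituted), C2 and C4 lie in ring A, and C8 lies in ring C. The C2 acetate and the C8 tiglate both point to the convex side, while C15 points into the cavity. Fragile groups are the primary allylic acetate on C13, the allylic (E)-tiglate on C8, the butenolide, and the tertiary C4 alcohol beside the cyclobutane (ionisation would trigger ring expansion). The real difficulty is the C5–C6 bond inside a crowded, syn-fused cyclobutane, together with two ester oxygens that sit on the face from which hydride reagents also attack. The feature that the key step uses is that the carbinol C6 is flanked by C7, which can be a ketone in a precursor: a C6/C7 dione in ring C has its C6 oxygen within reach of a hydrogen on C5 once ring A is already attached through C1–C10.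

## Logic of the disconnections

35 ⇒ 33 + 34. The C8–O(acyl) bond is cut. In 33 the hydroxyl stands on the concave face, which is what reduction of ketone 32 from the open face gives, so the ester must be made with inversion; 32 comes from dioxolane 31. This puts the sensitive tiglate last. The forward step must be an SN2 esterification at a shielded allylic carbinol without elimination.

31 ⇒ 30 ⇒ 29 ⇒ 28. The C2–O(acetyl) bond is cut in the same way: 30 is the convex-face reduction product of ketone 29, which is freed from 28 by hydrolysis of one of two dioxolanes and of the silyl ether. Both secondary esters thus trace back to carbons without stereochemistry. The hydrolysis must distinguish the ring A ketal from the ring C ketal next to the butenolide.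

28 ⇒ 27 ⇒ 26. The C13–O bond is cut, so C13 becomes a methyl group. Its hydrogens are the only allylic hydrogens of 26, because C8 is a ketal and C6 is fully substituted. The radical bromination must leave the ketal methylenes alone.

26 ⇒ 25 ⇒ 23 + 24. The butenolide is opened at C7=C11 and at O6–C12, which returns α-ketol 23 and a three-carbon phosphonate. The forward steps must acylate a tertiary cyclobutanol and olefinate a ketone between two fully substituted carbons; the olefination is intramolecular.

23 ⇒ 22. The C5–C6 bond of the cyclobutane is cut and the hydrogen goes back from O6 to C5. The four-membered ring and two stereocentres disappear, leaving two cyclopentanes joined by one bond. The forward step needs a C6 carbonyl that can be excited selectively, a single reachable γ-hydrogen site, and the correct C1/C10 relationship, since that alone decides syn against anti.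

22 ⇒ 21 ⇒ 20 ⇒ 19. The C6 and C7 oxygens are removed to an alkene and the C8 ketal goes back to an enone carbonyl. Regiochemistry becomes unambiguous, because C8 is masked before the other two carbonyls exist. The forward steps must dihydroxylate a hindered cyclopentene and oxidise the diol without C–C cleavage.

19 ⇒ 18 ⇒ 17. The C6=C7 bond is cut (aldol condensation) to a keto aldehyde, whose two carbonyls are unmasked together from the two terminal alkenes of 17. The aldehyde sits on the quaternary C10 and cannot enolise, and only the methyl enolate can close a ring.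

17 ⇒ 16 ⇒ 15 ⇒ 14 ⇒ 13. The C2 ketal goes back to the C2 carbinol and the vinyl group to a lactol, then to a lactone carbonyl (C6) bound to O2. O2 must reach the ketone level and be masked before ring C carries an enone (a free cis hydroxyl would add to it) and before base is used. C1 must keep its configuration during the short life of ketone 16.

13 ⇒ 11 + 12. The C9–C10 bond is cut. The cis-fused lactone is the control element for C10: the electrophile enters trans to the ring A bond at C1 and the methyl already present ends cis to it. That is the C1/C10 relationship that later makes rings A and C syn. The forward step is the quaternisation of a lactone enolate.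

11 ⇒ 10 ⇒ 9. The C4–O bond is cut: the tertiary alcohol comes from a trisubstituted alkene by Markovnikov hydration from the convex face of the bicyclic lactone. Face selectivity at the ring carbon farthest from the fusion is the demand.

9 ⇒ 7 ⇒ 4 ⇒ 1 + 2. The lactone C–O bond and then the C1–C10 bond are cut, the latter as a [3,3] shift that returns the oxygen to C4; last come the C4–C15 bond and the ester. One purchased stereocentre (C2 of 1) sets C1 through two stereospecific events, an anti 1,2-addition and a suprafacial rearrangement. The addition must be anti to the silyloxy group.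

## Other disconnections considered

Alternative 1: The cut runs through C6–C7, C11–C12 and C12–O, so ring C and the butenolide are removed together and the cyclobutanone alkyne A1 remains. Forward, Mo(CO)6 (zerovalent molybdenum) or Cp2Ti(PMe3)2 (divalent titanium) under CO would couple the C6 carbonyl, the tethered C7≡C11 alkyne and CO to the butenolide A2. The sequence is oxidative cyclisation to an oxametallacycle, CO insertion and reductive elimination.
- In its favour: two rings and three bonds form in one step. The C13 oxygen arrives with the alkyne, so no late allylic functionalisation is needed. The C2 acetate and the C8 oxygen already have their final configuration in A1, so the end game would be deprotections and two acylations. On step economy after the key step it is clearly better than the chosen plan, which needs ten steps there.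
- Equal: C6 is fixed by the tether (ring C must fuse cis to the cyclobutane), just as C6 is dictated by C10 in the chosen plan.
- Against it here: A1 is a cis-fused bicycloheptanone whose quaternary C10 must already carry methyl and side chain in the arrangement that makes the rings syn. A ketene cycloaddition to an unsymmetrical, oxygenated cyclopentene would have to control regiochemistry, this centre and the remote C8 carbinol together. Carbonyl Pauson–Khand reactions are most reliable for aldehydes and unhindered ketones; a strained cyclobutanone next to a quaternary carbon invites insertion of the low-valent metal into the acyl C–C bond. The titanium reagent is stoichiometric.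
- Comparison: better after its key step, weaker before it. The chosen plan derives C1 and C10 from a lactone template and leaves one C–C bond to the risky step.

Alternative 2: The cut is C1–C2 in ring A. The precursor A3 is a cyclobutenyl triflate (ring C plus four-membered ring) with the C2 aldehyde at the end of a chain on C5. Forward, CrCl2 with catalytic NiCl2 would turn the triflate into a vinylchromium species of trivalent chromium that adds to the aldehyde and closes ring A as the allylic alcohol A4.
- In its favour: this coupling tolerates dense functionality. There is no diradical that can fragment, which is a point on which it is better than the chosen plan. The syn arrangement would come from hydrogenating C1=C5 from the face of the C10 methyl and O6, the exposed face of the bicycle, possibly guided by the C2 hydroxyl; this argument is at least as convincing as the chosen plan's reliance on C1/C10. The C2 carbinol arises directly, which could save the reduction and inversion at C2.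
- Against it here: A4 contains a tetrasubstituted alkene shared by a four- and a five-membered ring, and the ring closure has to create that strain. No obvious element controls C2 in the addition. Hydrogenation of this alkene is demanding. In A4 the ketal is on C7 and C8 is a methylene, so the C8 oxygen must be introduced late. C4 has to be set in an open chain.
- Comparison: the coupling itself is more predictable than the photochemical hydrogen transfer, the steps around it less so; step count would be similar or higher.

Alternative 3: The cut is C6–C10. The precursor A5 is a 2-alkoxytropone fused to ring A, with O6 tied to O4 through an acetonide. Forward, irradiation above 300 nm would close C6–C10 by disrotatory 4π cyclisation of the C6=C5–C1=C10 diene to the bicyclic dienone A6.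
- In its favour: both fully substituted centres C6 and C10 form in one step from a flat precursor, by a long-known valence isomerisation of tropolone ethers. The tether passes the C4 configuration on to C6 and C10. A6 carries the C7 ketone for the butenolide and a C8=C9 enone, through which the C8 oxygen might be introduced from the convex face without inversion; on that point it is better than the chosen plan. The syn arrangement would again come from exo hydrogenation of C1=C5.
- Against it here: A5 is itself a long synthesis (an annulated tropolone with a quaternary carbinol and a mixed ketal on a tropolone oxygen), and which tropolone oxygen carries the tether must be controlled. Primary photoproducts of this class absorb light and can rearrange further. The hydrogenation must distinguish C1=C5 from C8=C9.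
- Comparison: both plans rest on a photochemical step; this one avoids diradical cleavage but risks secondary photolysis, and its precursor is harder to reach.

Key step: step 16

## Route

Step 1
Reactants: 1 (R)-4-(tert-butyldimethylsilyloxy)cyclopent-2-en-1-one; 2 propanoic anhydride
Product: 4 (1S,4R)-4-(tert-butyldimethylsilyloxy)-1-methylcyclopent-2-en-1-yl propanoate, via lithium alkoxide 3 (not isolated)
Conditions: MeLi, Et2O, −78 °C; then 2, −78 → 0 °C
Reagents that add atoms: methyllithium [Li]C
Why: 1,2-addition of an organolithium to the enone carbonyl from the face away from the silyloxy group should place O4 cis to O2 (C15 trans), and the tertiary alkoxide is acylated in the flask. O4 is only the handle for step 2; any minor epimer is lost in step 3 because it cannot lactonise.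

Step 2
Reactants: 4 (1S,4R)-4-(tert-butyldimethylsilyloxy)-1-methylcyclopent-2-en-1-yl propanoate
Product: 7 2-[(1R,2R)-2-(tert-butyldimethylsilyloxy)-4-methylcyclopent-3-en-1-yl]propanoic acid, via silyl ketene acetal 5 (not isolated), via trimethylsilyl ester 6 (not isolated)
Conditions: LiN(i-Pr)2, THF, −78 °C; Me3SiCl, Et3N, −78 → 23 °C; aq. HCl work-up
Reagents that add atoms: none
Why: Ireland–Claisen rearrangement; the [3,3] shift is suprafacial across the cyclopentene, so C10 is delivered to C1 on the face that carried O4, cis to O2 (sets C1). The alkene ends at C4=C5 with C15 on it; the configuration at C10 stays open until step 6.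

Step 3
Reactants: 7 2-[(1R,2R)-2-(tert-butyldimethylsilyloxy)-4-methylcyclopent-3-en-1-yl]propanoic acid
Product: 9 (3aR,6aR)-3,5-dimethyl-3,3a,6,6a-tetrahydro-2H-cyclopenta[b]furan-2-one, via hydroxy acid 8 (not isolated)
Conditions: HF (48% aq.), MeCN, 0 → 23 °C
Reagents that add atoms: none
Why: Cleavage of the secondary silyl ether, then lactonisation of the cis γ-hydroxy acid. Only the cis isomer can close the five-membered lactone, which becomes the template for C10.

Step 4
Reactants: 9 (3aR,6aR)-3,5-dimethyl-3,3a,6,6a-tetrahydro-2H-cyclopenta[b]furan-2-one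
Product: 10 (3aR,5S,6aR)-5-hydroxy-3,5-dimethylhexahydro-2H-cyclopenta[b]furan-2-one
Conditions: Mn(dpm)3 (cat., dpm = dipivaloylmethanate), PhSiH3, O2 (1 atm), i-PrOH/CH2Cl2, 0 → 23 °C
Reagents that add atoms: dioxygen O=O
Why: Mukaiyama hydration: hydrogen-atom transfer to C5, capture of the tertiary C4 radical by O2, then reduction to the alcohol, with Markovnikov regiochemistry. O2 should approach the cis-fused bicycle from its convex face, which puts O4 trans to the C1–C10 bond as in the target (sets C4).

Step 5
Reactants: 10 (3aR,5S,6aR)-5-hydroxy-3,5-dimethylhexahydro-2H-cyclopenta[b]furan-2-one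
Product: 11 (3aR,5S,6aR)-3,5-dimethyl-5-(triethylsilyloxy)hexahydro-2H-cyclopenta[b]furan-2-one
Conditions: Et3SiOTf, 2,6-lutidine, CH2Cl2, −78 → 0 °C
Reagents that add atoms: triethylsilyl trifluoromethanesulfonate CC[Si](CC)(CC)OS(=O)(=O)C(F)(F)F
Why: Silylation of a tertiary alcohol with a silyl triflate. O4 stays masked until after O6 has been acylated (step 17), so that O6 is then the only free hydroxyl.

Step 6
Reactants: 11 (3aR,5S,6aR)-3,5-dimethyl-5-(triethylsilyloxy)hexahydro-2H-cyclopenta[b]furan-2-one; 12 3-bromo-2-methylprop-1-ene
Product: 13 (3R,3aR,5S,6aR)-3,5-dimethyl-3-(2-methylprop-2-en-1-yl)-5-(triethylsilyloxy)hexahydro-2H-cyclopenta[b]furan-2-one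
Conditions: LiN(i-Pr)2, THF, −78 °C; then 12, DMPU, −78 → −20 °C
Reagents that add atoms: none
Why: Alkylation of a γ-lactone enolate: the electrophile should enter C10 trans to the ring A bond C1–C5 (convex face), leaving C14 cis to it. This sets C10 relative to C1 in the sense that later makes rings A and C syn; both C10 epimers of 11 give the same enolate.

Step 7
Reactants: 13 (3R,3aR,5S,6aR)-3,5-dimethyl-3-(2-methylprop-2-en-1-yl)-5-(triethylsilyloxy)hexahydro-2H-cyclopenta[b]furan-2-one
Product: 14 (3R,3aR,5S,6aR)-3,5-dimethyl-3-(2-methylprop-2-en-1-yl)-5-(triethylsilyloxy)hexahydro-2H-cyclopenta[b]furan-2-ol (both anomers)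
Conditions: i-Bu2AlH, CH2Cl2, −78 °C; aq. potassium sodium tartrate
Reagents that add atoms: none
Why: Partial reduction of a lactone to the lactol at low temperature; the quaternary α-carbon slows over-reduction.

Step 8
Reactants: 14 (3R,3aR,5S,6aR)-3,5-dimethyl-3-(2-methylprop-2-en-1-yl)-5-(triethylsilyloxy)hexahydro-2H-cyclopenta[b]furan-2-ol
Product: 15 (1R,2R,4S)-2-[(3S)-3,5-dimethylhexa-1,5-dien-3-yl]-4-methyl-4-(triethylsilyloxy)cyclopentan-1-ol
Conditions: Ph3PCH3Br, KOt-Bu, THF, 0 → 50 °C
Reagents that add atoms: methyltriphenylphosphonium bromide C[P+](c1ccccc1)(c1ccccc1)c1ccccc1.[Br-]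
Why: Wittig methylenation of the open hydroxy-aldehyde form of the lactol. The aldehyde on the quaternary C10 cannot epimerise; the step frees O2 for oxidation and stores C6 as a vinyl group.

Step 9
Reactants: 15 (1R,2R,4S)-2-[(3S)-3,5-dimethylhexa-1,5-dien-3-yl]-4-methyl-4-(triethylsilyloxy)cyclopentan-1-ol
Product: 16 (2R,4S)-2-[(3S)-3,5-dimethylhexa-1,5-dien-3-yl]-4-methyl-4-(triethylsilyloxy)cyclopentan-1-one
Conditions: Dess–Martin periodinane, NaHCO3, CH2Cl2, 0 → 23 °C
Reagents that add atoms: none
Why: Dess–Martin oxidation of the secondary alcohol under buffered, non-basic conditions, so that C1 (now α to a ketone) should keep its configuration. The stereocentre at C2 is erased on purpose and rebuilt in steps 22 and 23.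

Step 10
Reactants: 16 (2R,4S)-2-[(3S)-3,5-dimethylhexa-1,5-dien-3-yl]-4-methyl-4-(triethylsilyloxy)cyclopentan-1-one
Product: 17 (6R,8S)-6-[(3S)-3,5-dimethylhexa-1,5-dien-3-yl]-8-methyl-8-(triethylsilyloxy)-1,4-dioxaspiro[4.4]nonane
Conditions: Me3SiOCH2CH2OSiMe3, Me3SiOTf (cat.), CH2Cl2, −78 → −20 °C
Reagents that add atoms: 1,2-bis(trimethylsilyloxy)ethane C[Si](C)(C)OCCO[Si](C)(C)C
Why: Silyl-triflate-catalysed ketalisation with the bis-silyl ether of ethylene glycol (aprotic, no water formed). It removes the acidity of H1 before any base is used and leaves C2 without hydrogen for the photochemical step.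

Step 11
Reactants: 17 (6R,8S)-6-[(3S)-3,5-dimethylhexa-1,5-dien-3-yl]-8-methyl-8-(triethylsilyloxy)-1,4-dioxaspiro[4.4]nonane
Product: 18 (2R)-2-methyl-2-[(6R,8S)-8-methyl-8-(triethylsilyloxy)-1,4-dioxaspiro[4.4]nonan-6-yl]-4-oxopentanal
Conditions: O3, CH2Cl2, −78 °C; then Me2S, −78 → 23 °C; aqueous wash
Reagents that add atoms: ozone [O-][O+]=O
Why: Ozonolysis with reductive work-up cleaves both terminal alkenes: the vinyl group gives the C6 aldehyde and the methallyl group the C8 methyl ketone (C7 as its methyl). Formaldehyde is washed out before base is applied.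

Step 12
Reactants: 18 (2R)-2-methyl-2-[(6R,8S)-8-methyl-8-(triethylsilyloxy)-1,4-dioxaspiro[4.4]nonan-6-yl]-4-oxopentanal
Product: 19 (4S)-4-methyl-4-[(6R,8S)-8-methyl-8-(triethylsilyloxy)-1,4-dioxaspiro[4.4]nonan-6-yl]cyclopent-2-en-1-one
Conditions: KOH, MeOH, 23 → 45 °C
Reagents that add atoms: none
Why: Intramolecular aldol condensation. The aldehyde on C10 cannot enolise and only the C7 methyl enolate can reach it through a five-membered ring, so a single cyclopentenone (C8 ketone, C6=C7) should form; no stereocentre is touched.

Step 13
Reactants: 19 (4S)-4-methyl-4-[(6R,8S)-8-methyl-8-(triethylsilyloxy)-1,4-dioxaspiro[4.4]nonan-6-yl]cyclopent-2-en-1-one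
Product: 20 bis-dioxolane cyclopentene (C8 ethylene ketal of 19, C6=C7 kept)
Conditions: Me3SiOCH2CH2OSiMe3, Me3SiOTf (cat.), CH2Cl2, −78 → −10 °C
Reagents that add atoms: 1,2-bis(trimethylsilyloxy)ethane C[Si](C)(C)OCCO[Si](C)(C)C
Why: Ketalisation of the enone carbonyl under the same aprotic conditions. The double bond cannot leave conjugation toward the quaternary C10, and C8 is masked before C6 and C7 are oxidised, which fixes the regiochemistry of the dione.

Step 14
Reactants: 20 bis-dioxolane cyclopentene
Product: 21 cis-C6,C7-diol of 20
Conditions: OsO4 (cat.), N-methylmorpholine N-oxide, acetone/H2O, 23 °C; aq. Na2SO3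
Reagents that add atoms: N-methylmorpholine N-oxide C[N+]1([O-])CCOCC1; water O
Why: Catalytic osmium tetroxide dihydroxylation of the only alkene; either face gives a cis diol and both converge in step 15.

Step 15
Reactants: 21 cis-C6,C7-diol
Product: 22 ring C 1,2-dione (C6 and C7 ketones, C2 and C8 dioxolanes, C4 triethylsilyl ether; C1, C4, C10 as in the target)
Conditions: DMSO, (CF3CO)2O, CH2Cl2, −78 °C; then Et3N, −78 → 0 °C
Reagents that add atoms: none
Why: Swern-type oxidation of a vicinal diol gives the 1,2-dione without C–C cleavage. The dione cannot enolise because C10 is quaternary and C8 is a ketal.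

Step 16
Reactants: 22 ring C 1,2-dione
Product: 23 tricyclic α-ketol (C6 hydroxyl, C7 ketone, cyclobutane C1/C5/C6/C10 syn-fused to rings A and C; C2 and C8 dioxolanes, C4 triethylsilyl ether)
Conditions: hν (blue LEDs, 450 nm), degassed benzene (0.01 M), 10 °C
Reagents that add atoms: none
Why: Norrish–Yang photocyclisation: visible light excites only the 1,2-dione (n,π*), and in the triplet state O6 takes a hydrogen from C5 through a six-membered transition state (O6, C6, C10, C1, C5, H). The hydroxy 1,4-diradical (C6, stabilised by the C7 carbonyl, and C5) then closes the four-membered ring by radical recombination, forming C5–C6. The closest known reaction type is the photocyclisation of 1,2-diketones to hydroxycyclobutanones, in which the remote carbonyl abstracts; here both carbonyls are held s-cis in ring C, O7 points away from every hydrogen, and only O6 has a γ-hydrogen within reach, so the surviving ketone (C7) lies outside the new ring. The cyclobutane must be cis-fused to both five-membered rings: at C5 the new bond enters on the β face next to the C1–C10 bond (controlled by C1), and at C6 it enters next to C1 on ring C, leaving O6 on the face of C14 (controlled by C10). Because step 6 placed C14 and H1 on the same side of the future cyclobutane, the two cyclopentanes end up syn. Site selectivity is secured by the substrate: C2 has no hydrogen, the C8 ketal prevents enolisation, the dioxolane hydrogens are tied back out of reach, and benzene offers no abstractable hydrogen. The selectivity not secured by structure is ring closure against cleavage of the C1–C10 bond in the diradical; the quaternary C10, low temperature and high dilution are the only handles. Light of 450 nm is not absorbed by the α-ketol product, so it should survive.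

Step 17
Reactants: 23 tricyclic α-ketol; 24 2-(diethoxyphosphoryl)propanoic acid
Product: 25 O6 2-(diethoxyphosphoryl)propanoate of 23 (both epimers at C11)
Conditions: N,N'-dicyclohexylcarbodiimide, DMAP (cat.), CH2Cl2, 0 → 23 °C
Reagents that add atoms: none
Why: Carbodiimide esterification with an α-phosphono acid, which can react through its ketene and so reach a tertiary hydroxyl. O4 is silylated, so O6 is the only free hydroxyl, and acylation also blocks acyloin-type ring expansion of the cyclobutanol.

Step 18
Reactants: 25 O6 phosphonopropanoate
Product: 26 tetracyclic α-methylbutenolide (C7=C11, C13 methyl; C2 and C8 dioxolanes, C4 triethylsilyl ether)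
Conditions: NaH, THF, 0 → 40 °C
Reagents that add atoms: none
Why: Intramolecular Horner–Wadsworth–Emmons olefination of the C7 ketone by the tethered phosphonate closes the butenolide; five-membered ring formation compensates for the hindered ketone.

Step 19
Reactants: 26 tetracyclic α-methylbutenolide
Product: 27 C13 bromide of 26
Conditions: N-bromosuccinimide, AIBN (cat.), K2CO3, PhCF3, 80 °C
Reagents that add atoms: N-bromosuccinimide O=C1CCC(=O)N1Br
Why: Wohl–Ziegler bromination. C13–H is the only allylic C–H (C8 is a ketal, C6 is fully substituted), so the chain should select the C13 methyl; the carbonate removes HBr.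

Step 20
Reactants: 27 C13 bromide
Product: 28 C13 acetate (C2 and C8 dioxolanes, C4 triethylsilyl ether)
Conditions: KOAc, 18-crown-6 (cat.), DMF, 23 °C
Reagents that add atoms: potassium acetate [K+].[O-]C(C)=O
Why: SN2 displacement of a primary allylic bromide by acetate; attack at C7 (SN2′) is excluded by full substitution.

Step 21
Reactants: 28 C13 acetate
Product: 29 C2 ketone with free C4 hydroxyl (C8 dioxolane kept)
Conditions: 1 M HCl (aq.), THF, 0 → 23 °C, followed closely
Reagents that add atoms: water O
Why: Acid hydrolysis. The ring A dioxolane (an ordinary cyclopentanone ketal) and the silyl ether should cleave well before the ring C dioxolane, whose oxocarbenium ion would sit on the electron-poor C7=C11–C12=O system. C1 is now a cyclobutane fusion carbon and cannot epimerise.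

Step 22
Reactants: 29 C2 ketone
Product: 30 2β-alcohol (hydroxyl on the concave face, cis to the C1–C10 bond)
Conditions: NaBH4, MeOH/CH2Cl2, −40 → −20 °C
Reagents that add atoms: none
Why: Borohydride reduction from the open α face (the β face looks into the cavity toward ring C) should give the 2β-alcohol. The tetrasubstituted butenolide, the acetate and the ketal are not reduced at this temperature.

Step 23
Reactants: 30 2β-alcohol
Product: 31 2α-acetate (C2 as in the target; C8 dioxolane, C13 acetate, free C4 hydroxyl)
Conditions: AcOH, PPh3, diisopropyl azodicarboxylate, toluene, 0 → 23 °C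
Reagents that add atoms: acetic acid CC(=O)O
Why: Mitsunobu esterification inverts C2: acetate enters from the open α face, which sets C2 as in the target. The tertiary C4 hydroxyl does not react.

Step 24
Reactants: 31 2α-acetate
Product: 32 C8 ketone (γ-oxo butenolide)
Conditions: In(OTf)3 (cat.), acetone/H2O, 23 → 50 °C
Reagents that add atoms: water O
Why: Lewis-acid-catalysed hydrolysis of the remaining, less reactive dioxolane, under conditions mild enough for the tertiary alcohol beside the cyclobutane and for both acetates.

Step 25
Reactants: 32 C8 ketone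
Product: 33 C8 alcohol with the hydroxyl on the concave face (C8 epimer of the natural alcohol)
Conditions: NaBH4, CeCl3·7H2O, MeOH, −78 °C
Reagents that add atoms: none
Why: Luche reduction (1,2-selective) from the face of C14 and O6, the only open face because ring A covers the other, should give the C8 epimer of the natural alcohol.

Step 26
Reactants: 33 C8 alcohol; 34 (E)-2-methylbut-2-enoic acid (tiglic acid)
Product: 35 CNP0210373.1
Conditions: PPh3, diisopropyl azodicarboxylate, toluene, 0 → 23 °C
Reagents that add atoms: none
Why: Mitsunobu esterification inverts C8: the carboxylate enters from the open face, which sets C8 as in the target. The E geometry of the acid is untouched and the tertiary hydroxyl is inert.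

## Compound list

1 | (R)-4-(tert-butyldimethylsilyloxy)cyclopent-2-en-1-one | O=C1C=C[C@H](O[Si](C)(C)C(C)(C)C)C1 | starting material
2 | propanoic anhydride | CCC(=O)OC(=O)CC | starting material
3 | lithium (1S,4R)-4-(tert-butyldimethylsilyloxy)-1-methylcyclopent-2-en-1-olate | C[C@@]1([O-])C=C[C@H](O[Si](C)(C)C(C)(C)C)C1.[Li+] | intermediate
4 | (1S,4R)-4-(tert-butyldimethylsilyloxy)-1-methylcyclopent-2-en-1-yl propanoate | CCC(=O)O[C@]1(C)C=C[C@H](O[Si](C)(C)C(C)(C)C)C1 | intermediate
5 | trimethylsilyl ketene acetal of 4 (E/Z mixture) | CC=C(O[Si](C)(C)C)O[C@]1(C)C=C[C@H](O[Si](C)(C)C(C)(C)C)C1 | intermediate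
6 | trimethylsilyl 2-[(1R,2R)-2-(tert-butyldimethylsilyloxy)-4-methylcyclopent-3-en-1-yl]propanoate | C[Si](C)(C)OC(=O)C(C)[C@H]1C=C(C)C[C@H]1O[Si](C)(C)C(C)(C)C | intermediate
7 | 2-[(1R,2R)-2-(tert-butyldimethylsilyloxy)-4-methylcyclopent-3-en-1-yl]propanoic acid (both epimers at the future C10) | OC(=O)C(C)[C@H]1C=C(C)C[C@H]1O[Si](C)(C)C(C)(C)C | intermediate
8 | 2-[(1R,2R)-2-hydroxy-4-methylcyclopent-3-en-1-yl]propanoic acid | OC(=O)C(C)[C@H]1C=C(C)C[C@H]1O | intermediate
9 | (3aR,6aR)-3,5-dimethyl-3,3a,6,6a-tetrahydro-2H-cyclopenta[b]furan-2-one (both C3 epimers) | O=C1C(C)[C@H]2C=C(C)C[C@H]2O1 | intermediate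
10 | (3aR,5S,6aR)-5-hydroxy-3,5-dimethylhexahydro-2H-cyclopenta[b]furan-2-one (hydroxyl on the convex face) | O=C1C(C)[C@H]2C[C@](C)(O)C[C@H]2O1 | intermediate
11 | (3aR,5S,6aR)-3,5-dimethyl-5-(triethylsilyloxy)hexahydro-2H-cyclopenta[b]furan-2-one | O=C1C(C)[C@H]2C[C@](C)(O[Si](CC)(CC)CC)C[C@H]2O1 | intermediate
12 | 3-bromo-2-methylprop-1-ene | BrCC(C)=C | starting material
13 | (3R,3aR,5S,6aR)-3,5-dimethyl-3-(2-methylprop-2-en-1-yl)-5-(triethylsilyloxy)hexahydro-2H-cyclopenta[b]furan-2-one | O=C1[C@](C)(CC(C)=C)[C@H]2C[C@](C)(O[Si](CC)(CC)CC)C[C@H]2O1 | intermediate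
14 | (3R,3aR,5S,6aR)-3,5-dimethyl-3-(2-methylprop-2-en-1-yl)-5-(triethylsilyloxy)hexahydro-2H-cyclopenta[b]furan-2-ol (both anomers) | OC1[C@](C)(CC(C)=C)[C@H]2C[C@](C)(O[Si](CC)(CC)CC)C[C@H]2O1 | intermediate
15 | (1R,2R,4S)-2-[(3S)-3,5-dimethylhexa-1,5-dien-3-yl]-4-methyl-4-(triethylsilyloxy)cyclopentan-1-ol | C=C[C@](C)(CC(C)=C)[C@H]1C[C@](C)(O[Si](CC)(CC)CC)C[C@H]1O | intermediate
16 | (2R,4S)-2-[(3S)-3,5-dimethylhexa-1,5-dien-3-yl]-4-methyl-4-(triethylsilyloxy)cyclopentan-1-one | C=C[C@](C)(CC(C)=C)[C@H]1C[C@](C)(O[Si](CC)(CC)CC)CC1=O | intermediate
17 | (6R,8S)-6-[(3S)-3,5-dimethylhexa-1,5-dien-3-yl]-8-methyl-8-(triethylsilyloxy)-1,4-dioxaspiro[4.4]nonane | C=C[C@](C)(CC(C)=C)[C@H]1C[C@](C)(O[Si](CC)(CC)CC)CC12OCCO2 | intermediate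
18 | (2R)-2-methyl-2-[(6R,8S)-8-methyl-8-(triethylsilyloxy)-1,4-dioxaspiro[4.4]nonan-6-yl]-4-oxopentanal | O=C[C@](C)(CC(C)=O)[C@H]1C[C@](C)(O[Si](CC)(CC)CC)CC12OCCO2 | intermediate
19 | (4S)-4-methyl-4-[(6R,8S)-8-methyl-8-(triethylsilyloxy)-1,4-dioxaspiro[4.4]nonan-6-yl]cyclopent-2-en-1-one | O=C1C=C[C@](C)(C1)[C@H]2C[C@](C)(O[Si](CC)(CC)CC)CC23OCCO3 | intermediate
20 | bis-dioxolane cyclopentene (C8 ethylene ketal of 19, C6=C7; C2 dioxolane, C4 triethylsilyl ether) | O1CCOC12C=C[C@](C)(C2)[C@H]3C[C@](C)(O[Si](CC)(CC)CC)CC34OCCO4 | intermediate
21 | cis-C6,C7-diol of 20 (either face) | O1CCOC12C(O)C(O)[C@](C)(C2)[C@H]3C[C@](C)(O[Si](CC)(CC)CC)CC34OCCO4 | intermediate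
22 | ring C 1,2-dione joined to ring A by C1–C10 (C2 and C8 dioxolanes, C4 triethylsilyl ether; C1, C4, C10 as in the target) | O=C1C(=O)C2(OCCO2)C[C@]1(C)[C@@H]2C3(OCCO3)C[C@@](C)(O[Si](CC)(CC)CC)C2 | intermediate
23 | tricyclic α-ketol (C6 hydroxyl, C7 ketone, syn-fused cyclobutane; C2 and C8 dioxolanes, C4 triethylsilyl ether) | O=C1C2(OCCO2)C[C@]2(C)[C@@H]3C4(OCCO4)C[C@@](C)(O[Si](CC)(CC)CC)[C@@H]3[C@@]21O | intermediate
24 | 2-(diethoxyphosphoryl)propanoic acid | CCOP(=O)(OCC)C(C)C(=O)O | starting material
25 | O6 2-(diethoxyphosphoryl)propanoate of 23 (both C11 epimers) | O=C1C2(OCCO2)C[C@]2(C)[C@@H]3C4(OCCO4)C[C@@](C)(O[Si](CC)(CC)CC)[C@@H]3[C@@]21OC(=O)C(C)P(=O)(OCC)OCC | intermediate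
26 | tetracyclic α-methylbutenolide (C13 methyl; C2 and C8 dioxolanes, C4 triethylsilyl ether) | C12(OCCO1)C[C@]3(C)[C@@H]4C5(OCCO5)C[C@@](C)(O[Si](CC)(CC)CC)[C@@H]4[C@@]36OC(=O)C(C)=C26 | intermediate
27 | C13 bromide of 26 | C12(OCCO1)C[C@]3(C)[C@@H]4C5(OCCO5)C[C@@](C)(O[Si](CC)(CC)CC)[C@@H]4[C@@]36OC(=O)C(CBr)=C26 | intermediate
28 | C13 acetate (C2 and C8 dioxolanes, C4 triethylsilyl ether) | C12(OCCO1)C[C@]3(C)[C@@H]4C5(OCCO5)C[C@@](C)(O[Si](CC)(CC)CC)[C@@H]4[C@@]36OC(=O)C(COC(C)=O)=C26 | intermediate
29 | C2 ketone with free C4 hydroxyl (C8 dioxolane, C13 acetate) | C12(OCCO1)C[C@]3(C)[C@@H]4C(=O)C[C@@](C)(O)[C@@H]4[C@@]36OC(=O)C(COC(C)=O)=C26 | intermediate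
30 | 2β-alcohol (C2 epimeric to the target; C8 dioxolane, C13 acetate) | C12(OCCO1)C[C@]3(C)[C@@H]4[C@H](O)C[C@@](C)(O)[C@@H]4[C@@]36OC(=O)C(COC(C)=O)=C26 | intermediate
31 | 2α-acetate (C2 as in the target; C8 dioxolane, C13 acetate) | C12(OCCO1)C[C@]3(C)[C@@H]4[C@@H](OC(C)=O)C[C@@](C)(O)[C@@H]4[C@@]36OC(=O)C(COC(C)=O)=C26 | intermediate
32 | C8 ketone (2α-acetate, C13 acetate, free C4 hydroxyl) | O=C1C[C@]2(C)[C@@H]3[C@@H](OC(C)=O)C[C@@](C)(O)[C@@H]3[C@@]24OC(=O)C(COC(C)=O)=C14 | intermediate
33 | C8 alcohol, hydroxyl on the concave face (C8 epimeric to the target) | O[C@@H]1C[C@]2(C)[C@@H]3[C@@H](OC(C)=O)C[C@@](C)(O)[C@@H]3[C@@]24OC(=O)C(COC(C)=O)=C14 | intermediate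
34 | (E)-2-methylbut-2-enoic acid (tiglic acid) | C/C=C(\C)C(=O)O | starting material
35 | CNP0210373.1 | C/C=C(\C)C(=O)O[C@H]1C[C@]2(C)[C@@H]3[C@@H](OC(C)=O)C[C@@](C)(O)[C@@H]3[C@@]23OC(=O)C(COC(C)=O)=C13 | target

## Step count and least certain steps

Total step count: 26. Longest linear sequence: 26 steps (1 to 35); 2, 12, 24 and 34 are purchased.

Step 16 (key step). The process most likely to fail is partition of the 1,4-diradical toward cleavage of the C1–C10 bond instead of ring closure. Cleavage would give a conjugated enol in ring C and a cyclopentene, and it is helped by the strain of the syn-fused cyclobutane that closure must build; return of the hydrogen to C5 merely regenerates 22. Fallback (a different chromophore and redox sequence): set out from 22 and remove the acyl group from the ketyl centre, so that cleavage would no longer give a conjugated enol.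
- NaBH4 (limiting, −78 °C) should reduce the more electrophilic, ketal-flanked C7 carbonyl to the C6-ketone C7-alcohol F1.
- Me3SiCl and imidazole give its C7 trimethylsilyl ether F2.
- Irradiation at 300 nm in degassed MeCN (Norrish–Yang cyclisation of a mono-ketone, with C5–H still the only γ-hydrogen in reach) should give the cyclobutanol C7 silyl ether F3. α-Cleavage of the excited ketone is the risk of this variant.
- K2CO3 in MeOH frees the C6,C7-diol F4, and Dess–Martin oxidation of its secondary hydroxyl returns to the route at 23.

Step 4. Facial selectivity in the capture of the C4 radical by O2 may be poor, because C4 is the ring carbon farthest from the fusion. Fallback from 9: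
- OsO4 (cat.) with N-methylmorpholine N-oxide should add both oxygens from the convex face to give the exo C4,C5-diol lactone F5.
- PhOC(S)Cl and pyridine convert the secondary C5 hydroxyl into the C5 O-phenyl thionocarbonate F6.
- Bu3SnH with AIBN (Barton–McCombie deoxygenation) removes the C5 oxygen and returns to the route at 10.

Step 17. Acylation of the hindered tertiary hydroxyl may be slow, which would leave the free α-ketol exposed to acyloin-type ring expansion of the cyclobutanol under the basic catalyst. Fallback from 23:
- Propanoic anhydride with DMAP, a small acylating agent, gives the O6 propanoate F7.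
- LiN(SiMe3)2 in THF at −78 °C should add the ester enolate to the C7 ketone (intramolecular aldol) to give the β-hydroxy lactone F8.
- SOCl2 in pyridine dehydrates F8; C11–H is the only hydrogen next to C7, so the alkene can only form at C7=C11, and the route is rejoined at 26.

Step 21. The two dioxolanes may hydrolyse at similar rates. Fallback from 28:
- 2 M HCl in THF at 40 °C removes both ketals and the silyl ether to give the C2,C8-diketone F9.
- NaBH4 with CeCl3·7H2O reduces both ketones from their open faces to the C2,C8-diol F10.
- MnO2 oxidises only the allylic C8 hydroxyl to give the 2β-hydroxy C8-ketone F11.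
- Mitsunobu esterification with AcOH then returns to the route at 32.

Step 26. Activation of the C8 hydroxyl, which lies under ring A, may fail or end in elimination toward C9. Fallback from 33:
- MsCl and Et3N at −20 °C give the C8 mesylate F12 with retention.
- Caesium tiglate (from 34 and Cs2CO3) with 18-crown-6 in toluene displaces it with inversion and returns to the route at 35.

## Further compounds

F1 | step 16 | C6-ketone C7-alcohol from mono-reduction of 22 | O=C1C(O)C2(OCCO2)C[C@]1(C)[C@@H]2C3(OCCO3)C[C@@](C)(O[Si](CC)(CC)CC)C2
F2 | step 16 | C7 trimethylsilyl ether of F1 | O=C1C(O[Si](C)(C)C)C2(OCCO2)C[C@]1(C)[C@@H]2C3(OCCO3)C[C@@](C)(O[Si](CC)(CC)CC)C2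
F3 | step 16 | cyclobutanol C7 silyl ether | C[Si](C)(C)OC1C2(OCCO2)C[C@]2(C)[C@@H]3C4(OCCO4)C[C@@](C)(O[Si](CC)(CC)CC)[C@@H]3[C@@]21O
F4 | step 16 | tricyclic C6,C7-diol | OC1C2(OCCO2)C[C@]2(C)[C@@H]3C4(OCCO4)C[C@@](C)(O[Si](CC)(CC)CC)[C@@H]3[C@@]21O
F5 | step 4 | exo C4,C5-diol lactone | O=C1C(C)[C@H]2[C@H](O)[C@](C)(O)C[C@H]2O1
F6 | step 4 | C5 O-phenyl thionocarbonate of F5 | O=C1C(C)[C@H]2[C@H](OC(=S)Oc3ccccc3)[C@](C)(O)C[C@H]2O1
F7 | step 17 | O6 propanoate of 23 | O=C1C2(OCCO2)C[C@]2(C)[C@@H]3C4(OCCO4)C[C@@](C)(O[Si](CC)(CC)CC)[C@@H]3[C@@]21OC(=O)CC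
F8 | step 17 | β-hydroxy lactone (C7 hydroxyl, C11 methyl) | C12(OCCO1)C[C@]3(C)[C@@H]4C5(OCCO5)C[C@@](C)(O[Si](CC)(CC)CC)[C@@H]4[C@@]36OC(=O)C(C)C26O
F9 | step 21 | C2,C8-diketone with free C4 hydroxyl | O=C1C[C@]2(C)[C@@H]3C(=O)C[C@@](C)(O)[C@@H]3[C@@]24OC(=O)C(COC(C)=O)=C14
F10 | step 21 | C2,C8-diol (both hydroxyls on concave faces) | O[C@@H]1C[C@]2(C)[C@@H]3[C@H](O)C[C@@](C)(O)[C@@H]3[C@@]24OC(=O)C(COC(C)=O)=C14
F11 | step 21 | 2β-hydroxy C8-ketone | O=C1C[C@]2(C)[C@@H]3[C@H](O)C[C@@](C)(O)[C@@H]3[C@@]24OC(=O)C(COC(C)=O)=C14
F12 | step 26 | C8 mesylate of 33 | CS(=O)(=O)O[C@@H]1C[C@]2(C)[C@@H]3[C@@H](OC(C)=O)C[C@@](C)(O)[C@@H]3[C@@]24OC(=O)C(COC(C)=O)=C14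
A1 | alternative 1 | cyclobutanone alkyne (C6 ketone; C10 side chain C9–C8(OSi-t-BuMe2)–C7≡C11–C13 p-methoxybenzyl ether) | CC(C)(C)[Si](C)(C)O[C@H](C#CCOCc1ccc(OC)cc1)C[C@]2(C)[C@@H]3[C@@H](OC(C)=O)C[C@@](C)(O[Si](CC)(CC)CC)[C@@H]3C2=O
A2 | alternative 1 | protected tetracyclic butenolide | CC(C)(C)[Si](C)(C)O[C@H]1C[C@]2(C)[C@@H]3[C@@H](OC(C)=O)C[C@@](C)(O[Si](CC)(CC)CC)[C@@H]3[C@@]23OC(=O)C(COCc2ccc(OC)cc2)=C13
A3 | alternative 2 | cyclobutenyl triflate aldehyde (C1 triflate, C2 aldehyde on the C5 chain, C7 dioxolane) | C1C[C@]2(C)C(OS(=O)(=O)C(F)(F)F)=C([C@](C)(O[Si](CC)(CC)CC)CC=O)[C@]2(OCOC)C14OCCO4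
A4 | alternative 2 | tricyclic cyclobutene with C2 allylic alcohol | C1C[C@]2(C)C3=C([C@](C)(O[Si](CC)(CC)CC)C[C@@H]3O)[C@]2(OCOC)C14OCCO4
A5 | alternative 3 | ring A fused 2-alkoxytropone with O4–O6 acetonide | O=C1C=CC(C)=C2C3=C1OC(C)(C)O[C@]3(C)CC24OCCO4
A6 | alternative 3 | tricyclic dienone with C6 and C10 set | O=C1C=C[C@]2(C)C3=C4[C@@]21OC(C)(C)O[C@]4(C)CC35OCCO5
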